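The route rests on cutting the C4–C4a bond of the chroman. C4 is an unsubstituted methylene between C3 and the ring A carbon C4a, which lies ortho to O1 and ortho/para to the two other ring A oxygens, so ring A can act as a carbon nucleophile. In one operation an acid-activated terminal epoxide is opened at its CH2 carbon by that arene carbon, closing ring C and releasing the free C3 hydroxyl with C2 and C3 already set. The precursor is an open-chain (R,R) aryl ether in which O1–C2 is in place and C3/C4 are held as an oxirane, all phenols as benzyl ethers.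

Key step: step 4

Remark on the chemistry: the target is taken as the (2R,3R), 2,3-cis (epi-series) enantiomer as drawn. The tartrate in step 2 is assigned from the empirical face rule of the titanium–tartrate epoxidation: L-(+)-tartrate should consume the (R)-carbinol of 2 and leave the (S)-carbinol. The erythro epoxy alcohol 3 (S carbinol, R oxirane carbon) becomes the threo (R,R) ether 5 on inversion, and 5 carries the 2,3-cis arrangement.

Step 1
Reactants: 1 3,4,5-tris(benzyloxy)benzaldehyde
Product: 2 rac-1-[3,4,5-tris(benzyloxy)phenyl]prop-2-en-1-ol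
Conditions: CH2=CHMgBr (1.5 equiv), THF, −78 → 0 °C; then H2O (pH 7 buffer)
Reagents that add atoms: vinylmagnesium bromide, C=C[Mg]Br
Why: Grignard 1,2-addition of the vinyl nucleophile to the non-enolisable aryl aldehyde should give the secondary allylic alcohol cleanly, the new carbinol centre being left racemic on purpose for resolution in step 2.

Step 2
Reactants: 2 rac-1-[3,4,5-tris(benzyloxy)phenyl]prop-2-en-1-ol
Product: 3 (S)-[(R)-oxiran-2-yl][3,4,5-tris(benzyloxy)phenyl]methanol
Conditions: Ti(OiPr)4 (0.15 equiv), diisopropyl L-(+)-tartrate (0.20 equiv), t-BuOOH (0.5 equiv, anhydrous), 4 Å MS, CH2Cl2, −20 °C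
Reagents that add atoms: tert-butyl hydroperoxide, CC(C)(C)OO
Why: Sharpless kinetic resolution (titanium–tartrate epoxidation of a racemic secondary allylic alcohol) should epoxidise the (R)-carbinol enantiomer much faster than its antipode and on the face that gives the erythro product, so the catalyst selects the carbinol centre (S in 3 by the change of CIP priorities) and sets the oxirane centre (R), while the unreacted (S)-allylic alcohol is removed by chromatography.

Step 3
Reactants: 3 (S)-[(R)-oxiran-2-yl][3,4,5-tris(benzyloxy)phenyl]methanol, 4 3,5-bis(benzyloxy)phenol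
Product: 5 (R)-[(R)-oxiran-2-yl][3,4,5-tris(benzyloxy)phenyl]methyl 3,5-bis(benzyloxy)phenyl ether
Conditions: PPh3, DIAD, toluene, 0 °C → rt
Reagents that add atoms: none
Why: Mitsunobu etherification, in which the phenol should displace the oxyphosphonium derivative of the secondary benzylic alcohol by SN2 with inversion, turning the (S)-carbinol into the (R)-aryl ether threo to the untouched oxirane, with the electron-withdrawing oxirane and the non-polar solvent disfavouring ionisation at the benzylic carbon.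

Step 4
Reactants: 5 (R)-[(R)-oxiran-2-yl][3,4,5-tris(benzyloxy)phenyl]methyl 3,5-bis(benzyloxy)phenyl ether
Product: 6 (2R,3R)-5,7-bis(benzyloxy)-2-[3,4,5-tris(benzyloxy)phenyl]chroman-3-ol (penta-O-benzyl epigallocatechin)
Conditions: (CF3)2CHOH (HFIP)/CH2Cl2 (4:1), 0.01 M, 25 → 45 °C
Reagents that add atoms: none
Why: Hydrogen bonding from the fluoroalcohol polarises the terminal C–O bond of the oxirane, and the ring A carbon ortho to the ether oxygen (also ortho and para to the two benzyloxy groups) attacks the oxirane CH2 in an SN2-like way to give an arenium ion that rearomatises by proton loss, forming C4–C4a. This is an intramolecular Friedel–Crafts alkylation of the epoxy-arene type, the known conversion of electron-rich aryl glycidyl ethers into chroman-3-ols. Ring C closes in the 6-endo mode with respect to the oxirane, both oxirane carbons ending up in the new pyran. No stereocentre is formed, because the C2–O1 and C3–O bonds are not touched and the (R,R) configuration of 5 is carried over unchanged as (2R,3R) in 6. The step needs 6-endo rather than 5-exo opening, which the unhindered primary terminus and the inductive deactivation of the internal carbon by the neighbouring C2–O bond should secure, and it needs the benzylic aryl ether at C2 to survive, which the weak acidity of the medium, the only modest net donor power of the 3,4,5-trialkoxyphenyl group and the electron-poor neighbouring carbon should allow. The two ortho carbons of ring A are equivalent by symmetry and the para carbon cannot reach the oxirane, so no arene regioisomer can arise, and high dilution guards against intermolecular alkylation.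

Step 5
Reactants: 6 (2R,3R)-5,7-bis(benzyloxy)-2-[3,4,5-tris(benzyloxy)phenyl]chroman-3-ol, 7 4-(benzyloxy)benzoic acid
Product: 8 (2R,3R)-5,7-bis(benzyloxy)-2-[3,4,5-tris(benzyloxy)phenyl]chroman-3-yl 4-(benzyloxy)benzoate
Conditions: DCC, DMAP (cat.), CH2Cl2, 0 °C → rt
Reagents that add atoms: none
Why: Steglich esterification (carbodiimide activation with DMAP as acyl-transfer catalyst) should acylate the hindered secondary C3 hydroxyl of the benzylated flavan-3-ol without breaking any bond to C2 or C3, so both stereocentres are retained.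

Step 6
Reactants: 8 (2R,3R)-5,7-bis(benzyloxy)-2-[3,4,5-tris(benzyloxy)phenyl]chroman-3-yl 4-(benzyloxy)benzoate
Product: 9 (2R,3R)-5,7-dihydroxy-2-(3,4,5-trihydroxyphenyl)chroman-3-yl 4-hydroxybenzoate [epigallocatechin 3-O-(4-hydroxybenzoate)]
Conditions: H2 (1 atm), Pd(OH)2/C, THF/MeOH (1:1), rt; filtration under argon
Reagents that add atoms: none
Why: Catalytic hydrogenolysis should remove all six O-benzyl groups as toluene under neutral conditions that leave the aryl ester, the cyclic benzylic C2–O1 ether and both stereocentres intact.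

Compound list
1 | 3,4,5-tris(benzyloxy)benzaldehyde | O=Cc1cc(OCc2ccccc2)c(OCc2ccccc2)c(OCc2ccccc2)c1 | starting material
2 | rac-1-[3,4,5-tris(benzyloxy)phenyl]prop-2-en-1-ol (racemate) | OC(C=C)c1cc(OCc2ccccc2)c(OCc2ccccc2)c(OCc2ccccc2)c1 | intermediate
3 | (S)-[(R)-oxiran-2-yl][3,4,5-tris(benzyloxy)phenyl]methanol (erythro) | O[C@H]([C@H]1CO1)c1cc(OCc2ccccc2)c(OCc2ccccc2)c(OCc2ccccc2)c1 | intermediate
4 | 3,5-bis(benzyloxy)phenol | Oc1cc(OCc2ccccc2)cc(OCc2ccccc2)c1 | starting material
5 | (R)-[(R)-oxiran-2-yl][3,4,5-tris(benzyloxy)phenyl]methyl 3,5-bis(benzyloxy)phenyl ether (threo) | c1ccccc1COc1cc(OCc2ccccc2)cc(O[C@@H]([C@H]2CO2)c2cc(OCc3ccccc3)c(OCc3ccccc3)c(OCc3ccccc3)c2)c1 | intermediate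
6 | (2R,3R)-5,7-bis(benzyloxy)-2-[3,4,5-tris(benzyloxy)phenyl]chroman-3-ol | O[C@@H]1Cc2c(OCc3ccccc3)cc(OCc3ccccc3)cc2O[C@@H]1c1cc(OCc2ccccc2)c(OCc2ccccc2)c(OCc2ccccc2)c1 | intermediate
7 | 4-(benzyloxy)benzoic acid | OC(=O)c1ccc(OCc2ccccc2)cc1 | starting material
8 | (2R,3R)-5,7-bis(benzyloxy)-2-[3,4,5-tris(benzyloxy)phenyl]chroman-3-yl 4-(benzyloxy)benzoate | O=C(O[C@@H]1Cc2c(OCc3ccccc3)cc(OCc3ccccc3)cc2O[C@@H]1c1cc(OCc2ccccc2)c(OCc2ccccc2)c(OCc2ccccc2)c1)c1ccc(OCc2ccccc2)cc1 | intermediate
9 | (2R,3R)-5,7-dihydroxy-2-(3,4,5-trihydroxyphenyl)chroman-3-yl 4-hydroxybenzoate | O=C(O[C@@H]1Cc2c(O)cc(O)cc2O[C@@H]1c1cc(O)c(O)c(O)c1)c1ccc(O)cc1 | target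

Total step count: 6
Longest linear sequence: 6 steps (1 → 2 → 3 → 5 → 6 → 8 → 9)

Steps most likely to fail

Step 4 (key step). What may go wrong: ionisation of the benzylic C2–O1 ether under the protic activation (loss of the ring A phenol or scrambling at C2), opening at the internal oxirane carbon, or intermolecular alkylation outrunning ring closure. Fallback, setting out from 3 and 4 and returning at 6: the same C4–C4a bond would be made with reversed polarity, ring A acting as an aryl anion under basic conditions. Phenol 4 would be brominated ortho to the hydroxyl (NBS, CH2Cl2, −78 °C) to give 2-bromo-3,5-bis(benzyloxy)phenol F1. F1 would be coupled with 3 under the Mitsunobu conditions of step 3 to give (R)-[(R)-oxiran-2-yl][3,4,5-tris(benzyloxy)phenyl]methyl 2-bromo-3,5-bis(benzyloxy)phenyl ether F2. LiBr/AcOH in THF would open the oxirane at its primary carbon to the bromohydrin (1R,2S)-3-bromo-1-[2-bromo-3,5-bis(benzyloxy)phenoxy]-1-[3,4,5-tris(benzyloxy)phenyl]propan-2-ol F3. Silylation (Et3SiCl, imidazole, DMF) would give triethyl{[(1R,2S)-3-bromo-1-[2-bromo-3,5-bis(benzyloxy)phenoxy]-1-[3,4,5-tris(benzyloxy)phenyl]propan-2-yl]oxy}silane F4. Bromine–lithium exchange at the aryl bromide (n-BuLi, THF, −100 °C) followed by 6-exo-tet displacement of the primary bromide by the aryllithium (Parham cycloalkylation) would close ring C to (2R,3R)-5,7-bis(benzyloxy)-3-[(triethylsilyl)oxy]-2-[3,4,5-tris(benzyloxy)phenyl]chromane F5, and Bu4NF in THF would release 6.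

Step 3. What may go wrong: partial ionisation of the activated benzylic carbinol, so that the phenol is attached with incomplete inversion and the configuration at C2 is eroded, or attack of the phenol on the oxirane. Fallback, setting out from 2 and 4 and returning at 5: the C2–O1 bond would be made by SN2 opening of a trans-epoxide at its benzylic carbon, and the terminal oxirane would be built afterwards. Dilute acid (TsOH·H2O, aqueous THF, rt) would transpose racemic 2 to the conjugated (E)-3-[3,4,5-tris(benzyloxy)phenyl]prop-2-en-1-ol F6. Catalytic asymmetric epoxidation (Ti(OiPr)4, diethyl L-(+)-tartrate, t-BuOOH, 4 Å MS, CH2Cl2, −20 °C) should give {(2S,3S)-3-[3,4,5-tris(benzyloxy)phenyl]oxiran-2-yl}methanol F7. The sodium salt of 4 (NaOH, aqueous dioxane, 60 °C) should open F7 at the benzylic carbon with inversion to (2S,3R)-3-[3,5-bis(benzyloxy)phenoxy]-3-[3,4,5-tris(benzyloxy)phenyl]propane-1,2-diol F8. Selective acylation of the primary hydroxyl (4-nitrobenzoyl chloride, Et3N, CH2Cl2, −20 °C) would give (2S,3R)-3-[3,5-bis(benzyloxy)phenoxy]-2-hydroxy-3-[3,4,5-tris(benzyloxy)phenyl]propyl 4-nitrobenzoate F9, and mesylation (MsCl, Et3N, CH2Cl2, 0 °C) would give (2S,3R)-3-[3,5-bis(benzyloxy)phenoxy]-2-[(methylsulfonyl)oxy]-3-[3,4,5-tris(benzyloxy)phenyl]propyl 4-nitrobenzoate F10. K2CO3 in MeOH would cleave the ester, and the primary alkoxide would displace the mesylate with inversion at the secondary carbon to give 5.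

Step 2. What may go wrong: insufficient discrimination between the two carbinol enantiomers of a monosubstituted alkene, so that the enantiomeric purity of the epoxy alcohol erodes once conversion is pushed. Fallback, setting out from 2 and returning at 3: the carbinol centre would be fixed first by an enzyme, leaving the epoxidation only diastereocontrol. Immobilised Candida antarctica lipase B with vinyl acetate in toluene should acylate the (R)-enantiomer of 2 preferentially, in line with the empirical size rule for secondary alcohols, giving (R)-1-[3,4,5-tris(benzyloxy)phenyl]prop-2-en-1-yl acetate F11, separable from the unreacted (S)-alcohol. K2CO3 in MeOH would give (R)-1-[3,4,5-tris(benzyloxy)phenyl]prop-2-en-1-ol F12. The matched epoxidation of F12 (Ti(OiPr)4, diisopropyl L-(+)-tartrate, t-BuOOH, 4 Å MS, CH2Cl2, −20 °C), now run to full conversion, would return 3.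

Further compounds
F1 | step 4 | 2-bromo-3,5-bis(benzyloxy)phenol | Oc1cc(OCc2ccccc2)cc(OCc2ccccc2)c1Br
F2 | step 4 | (R)-[(R)-oxiran-2-yl][3,4,5-tris(benzyloxy)phenyl]methyl 2-bromo-3,5-bis(benzyloxy)phenyl ether | Brc1c(OCc2ccccc2)cc(OCc2ccccc2)cc1O[C@@H]([C@H]1CO1)c1cc(OCc2ccccc2)c(OCc2ccccc2)c(OCc2ccccc2)c1
F3 | step 4 | (1R,2S)-3-bromo-1-[2-bromo-3,5-bis(benzyloxy)phenoxy]-1-[3,4,5-tris(benzyloxy)phenyl]propan-2-ol | Brc1c(OCc2ccccc2)cc(OCc2ccccc2)cc1O[C@@H]([C@H](O)CBr)c1cc(OCc2ccccc2)c(OCc2ccccc2)c(OCc2ccccc2)c1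
F4 | step 4 | triethyl{[(1R,2S)-3-bromo-1-[2-bromo-3,5-bis(benzyloxy)phenoxy]-1-[3,4,5-tris(benzyloxy)phenyl]propan-2-yl]oxy}silane | Brc1c(OCc2ccccc2)cc(OCc2ccccc2)cc1O[C@@H]([C@H](O[Si](CC)(CC)CC)CBr)c1cc(OCc2ccccc2)c(OCc2ccccc2)c(OCc2ccccc2)c1
F5 | step 4 | (2R,3R)-5,7-bis(benzyloxy)-3-[(triethylsilyl)oxy]-2-[3,4,5-tris(benzyloxy)phenyl]chromane | CC[Si](CC)(CC)O[C@@H]1Cc2c(OCc3ccccc3)cc(OCc3ccccc3)cc2O[C@@H]1c1cc(OCc2ccccc2)c(OCc2ccccc2)c(OCc2ccccc2)c1
F6 | step 3 | (E)-3-[3,4,5-tris(benzyloxy)phenyl]prop-2-en-1-ol | OC/C=C/c1cc(OCc2ccccc2)c(OCc2ccccc2)c(OCc2ccccc2)c1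
F7 | step 3 | {(2S,3S)-3-[3,4,5-tris(benzyloxy)phenyl]oxiran-2-yl}methanol | OC[C@@H]1O[C@H]1c1cc(OCc2ccccc2)c(OCc2ccccc2)c(OCc2ccccc2)c1
F8 | step 3 | (2S,3R)-3-[3,5-bis(benzyloxy)phenoxy]-3-[3,4,5-tris(benzyloxy)phenyl]propane-1,2-diol | OC[C@H](O)[C@H](Oc1cc(OCc2ccccc2)cc(OCc2ccccc2)c1)c1cc(OCc2ccccc2)c(OCc2ccccc2)c(OCc2ccccc2)c1
F9 | step 3 | (2S,3R)-3-[3,5-bis(benzyloxy)phenoxy]-2-hydroxy-3-[3,4,5-tris(benzyloxy)phenyl]propyl 4-nitrobenzoate | O=C(OC[C@H](O)[C@H](Oc1cc(OCc2ccccc2)cc(OCc2ccccc2)c1)c1cc(OCc2ccccc2)c(OCc2ccccc2)c(OCc2ccccc2)c1)c1ccc(cc1)[N+](=O)[O-]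
F10 | step 3 | (2S,3R)-3-[3,5-bis(benzyloxy)phenoxy]-2-[(methylsulfonyl)oxy]-3-[3,4,5-tris(benzyloxy)phenyl]propyl 4-nitrobenzoate | O=C(OC[C@H](OS(C)(=O)=O)[C@H](Oc1cc(OCc2ccccc2)cc(OCc2ccccc2)c1)c1cc(OCc2ccccc2)c(OCc2ccccc2)c(OCc2ccccc2)c1)c1ccc(cc1)[N+](=O)[O-]
F11 | step 2 | (R)-1-[3,4,5-tris(benzyloxy)phenyl]prop-2-en-1-yl acetate | CC(=O)O[C@H](C=C)c1cc(OCc2ccccc2)c(OCc2ccccc2)c(OCc2ccccc2)c1
F12 | step 2 | (R)-1-[3,4,5-tris(benzyloxy)phenyl]prop-2-en-1-ol | O[C@H](C=C)c1cc(OCc2ccccc2)c(OCc2ccccc2)c(OCc2ccccc2)c1
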